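## The problem

The target is a tetrahydrofuran (ring atoms O1, C2, C3, C4, C5) whose C3 and C4 each carry an aryl(hydroxy)methyl arm. The carbinol carbon on C3 is called Cα and that on C4 is called Cα′; both aryl groups are 4-hydroxy-3-methoxyphenyl. The two arms are constitutionally identical, but the molecule has no C2 axis: C3 and C4 are both R (trans), whereas Cα is S and Cα′ is R. A synthesis therefore has to tell the two arms apart at some stage, because any symmetric approach converges on the diastereomer with like-configured carbinols. C3 and C4 must be set in the absolute sense. Once one of them is fixed, the other can be brought to trans by equilibration if it lies next to a carbonyl group. The ring carbons give only weak 1,2-induction at Cα and Cα′, and the two arms need opposite senses, so at least one carbinol must be set by a reagent. The 4-hydroxybenzylic alcohols ionise easily under acid (epimerisation, ether formation) and can be over-reduced on hydrogenolysis, and free phenols do not tolerate oxidants. The phenols therefore stay protected to the end and late steps must be neutral or basic. The enabling feature is that O1–C2–C3–Cα is an opened 2-(1-arylvinyl)oxirane, with Cα masked as an alkene carbon, while C5–C4–Cα′ is the β-carbon, α-carbon and carbonyl carbon of an aryl vinyl ketone. The ring can thus be closed by forming O1–C5 and C3–C4 in one operation, with the two benzylic carbons arriving at different oxidation levels.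

## Retrosynthesis

**Protecting groups (15 ⇒ 14 ⇒ 13).** The last cuts are the two aryl O–benzyl bonds of 14 and the O–Si bond of 13. Benzyl is chosen for the phenols because it survives Grignard, hydroperoxide, ylide, borane and periodate chemistry and leaves under neutral hydrogenolysis. A silyl ether on Cα′–OH is removed by fluoride without acid. The forward steps must spare the two benzylic C–OH bonds.

**Cα–H bond (13 ⇒ 12).** The (S)-carbinol at Cα is traced to aryl ketone 12. This is preferred to inverting a preformed alcohol, which would pass through an easily ionised 4-alkoxybenzylic centre. The forward reduction must be reagent-controlled, because the ring may favour either face.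

**Unmasking Cα (12 ⇒ 10 ⇒ 9).** The Cα carbonyl of 12 comes from the 1,1-disubstituted alkene of 10 by cleavage of C=CH2, through diol 11. The alternative of carrying a 3,4-diaroyl compound is rejected, because its two carbonyls would be equivalent and one catalyst could only give like-configured carbinols. Silyl ether 10 comes from alcohol 9; the silyl group prevents the γ-hydroxy ketone from closing to a hemiketal.

**Cα′–H bond (9 ⇒ 8).** The (R)-carbinol at Cα′ is traced to ketone 8 and is set by the antipode of the catalyst used later at Cα. The forward step must leave the alkene and the epimerisable C4 alone.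

**Ring formation (8 ⇒ 4 + 6).** Cutting O1–C5 and C3–C4 of 8 gives aryl vinyl ketone 4 and racemic vinyl epoxide 6. This removes the ring and both ring stereocentres at once and leaves two achiral or racemic fragments of about ten heavy atoms each from the same aldehyde. Cutting C3–C4 alone (an intramolecular allylation) would require a longer tethered precursor. The forward reaction must convert both enantiomers of 6 into one enantiomer of 8 and close the five-membered ring at the internal allyl terminus.

**Vinyl epoxide (6 ⇒ 5 ⇒ 4).** The C=CH2 bond of 6 is cut to epoxy ketone 5, and the oxirane of 5 to enone 4. Both fragments therefore come from one intermediate, and no enantioselective epoxidation is needed.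

**Enone (4 ⇒ 3 ⇒ 1 + 2).** Enone 4 comes from allylic alcohol 3, made by adding vinylmagnesium bromide 2 to O-benzylvanillin 1.

## Roads not taken

**Alternative 1:** The cut is at both benzylic C–O bonds of a bis-lactone. Anodic oxidation of (2R,3R)-dibenzylsuccinic acid A1 would turn each electron-rich benzyl group into a cation that the γ-carboxylate traps, giving the cis-fused exo,exo bis-lactone A2.
- Merits: the C3/C4 configuration comes from well-established succinate chemistry, both benzylic oxygens are installed in one step, and the rigid bicycle directs the aryl groups exo.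
- Weak points: A2 is C2-symmetric. Reduction of both lactones and ether closure between the primary carbinols would give the trans-tetrahydrofuran A3 with like-configured carbinols, which is the wrong diastereomer. One of two equivalent carbinols would then have to be inverted at an ionisation-prone centre, with no element to make the mono-inversion selective. Closing the ether between the primary hydroxyls also competes with attack by the benzylic hydroxyls, and the anode must oxidise the arene without Kolbe decarboxylation or over-oxidation of the product.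
- Comparison: this road is better in the reliability of absolute control at C3/C4. The chosen plan sets against it that the two arms are different from the moment the ring forms.

**Alternative 2:** The cut is at Cα–C3 and Cα′–C4. A (2+2) cycloaddition of diarylalkyne A4 with 2,5-dihydrofuran A5, mediated by monovalent cobalt (CoBr2, 1,3-bis(diphenylphosphino)propane, Zn, ZnI2), would give the meso cyclobutene A6. Ozonolysis of its double bond would give the cis-diketone A7.
- Merits: the whole skeleton is made in one step from a symmetric alkyne and a commodity alkene, and it is the shortest path to the diketone level.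
- Weak points: A6 and A7 are meso, so nothing is set in the absolute sense. Epimerisation of A7 to trans gives a racemic diketone with equivalent carbonyls, which one catalyst can only reduce to like-configured carbinols. A desymmetrising mono-reduction of A7 is conceivable but has no close model and gives a cis γ-hydroxy ketone that closes to a hemiketal. A5 is unstrained and can isomerise, and ozone must discriminate between a tetrasubstituted stilbene-type alkene and four electron-rich aryl ethers.
- Comparison: this road is better in convergence and step count. The chosen plan sets against it catalytic absolute control in the C–C bond-forming step and carbonyls that are unveiled one at a time.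

**Alternative 3:** The cut is at C3–C4 and both benzylic C–O bonds. Visible-light oxidation of one styrene of bis(cinnamyl) ether A8 by Ru(bpz)3(PF6)2 under O2 would cyclise the radical cation onto the second styrene and capture O2, giving the trans-fused endoperoxide A9. Reductive O–O cleavage and debenzylation would follow.
- Merits: it is by far the shortest road. One step forms the ring, the C3–C4 bond, both C–O bonds and four stereocentres at the correct oxidation level. No carbonyl reduction is needed, and electron-rich styrenes are the preferred substrates.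
- Weak points: the radical-cation manifold offers no handle for absolute control, so A9 is racemic. The relative configuration of A9 corresponds to like-configured carbinols, so O–O cleavage gives the racemic diol A10, and the target would still need resolution and inversion at one of two equivalent carbinols.
- Comparison: this road is clearly better in step and redox economy and would be the route of choice for the racemic C2-symmetric diastereomer. The chosen plan accepts roughly twice as many steps in return for enantiocontrol and independent setting of Cα and Cα′.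

Key step: step 5

Ar = 4-benzyloxy-3-methoxyphenyl. Locants in systematic names follow nomenclature rules and may differ from the skeleton numbering used above.

Assumption: the sense of induction of the annulation with this acceptor cannot be predicted with confidence; (R)-SEGPHOS is written, and its antipode would replace it, with nothing else changed, if the first run shows the opposite sense.

Assumption: in both oxazaborolidine reductions the aryl group acts as the larger ketone substituent, as in the acetophenone model, so the (S)-catalyst gives the (R)-carbinol and the (R)-catalyst the (S)-carbinol.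

## Route

Step 1
Reactants: 1 4-benzyloxy-3-methoxybenzaldehyde; 2 vinylmagnesium bromide
Product: 3 rac-1-(4-benzyloxy-3-methoxyphenyl)prop-2-en-1-ol
Conditions: 2 (1.2 equiv), THF, −78 to 0 °C; aq. NH4Cl
Reagents that add atoms: none
Why: Grignard 1,2-addition to an aryl aldehyde; the carbinol centre is racemic and is destroyed in step 2.

Step 2
Reactants: 3 rac-1-(4-benzyloxy-3-methoxyphenyl)prop-2-en-1-ol
Product: 4 1-(4-benzyloxy-3-methoxyphenyl)prop-2-en-1-one
Conditions: activated MnO2 (excess), CH2Cl2, rt; filtered and used at once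
Reagents that add atoms: none
Why: MnO2 oxidation of an alcohol that is both allylic and benzylic; the neutral heterogeneous conditions spare the polymerisation-prone aryl vinyl ketone, which is not stored.

Step 3
Reactants: 4 1-(4-benzyloxy-3-methoxyphenyl)prop-2-en-1-one
Product: 5 rac-(4-benzyloxy-3-methoxyphenyl)(oxiran-2-yl)methanone
Conditions: tBuOOH (in decane), DBU, CH2Cl2, 0 °C
Reagents that add atoms: tert-butyl hydroperoxide, CC(C)(C)OO
Why: Weitz–Scheffer nucleophilic epoxidation: the hydroperoxide anion adds to the unhindered β-carbon and the enolate closes on the O–O bond; a racemic epoxide suffices because step 5 is enantioconvergent.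

Step 4
Reactants: 5 rac-(4-benzyloxy-3-methoxyphenyl)(oxiran-2-yl)methanone
Product: 6 rac-2-[1-(4-benzyloxy-3-methoxyphenyl)ethenyl]oxirane
Conditions: Ph3PCH3Br, KOtBu, THF, 0 °C to rt; chromatography on Et3N-deactivated silica
Reagents that add atoms: methyltriphenylphosphonium bromide, [Br-].C[P+](c1ccccc1)(c1ccccc1)c1ccccc1
Why: Wittig methylenation of an α,β-epoxy ketone, a standard entry to vinyl epoxides; the non-stabilised ylide attacks the carbonyl far faster than the oxirane, and the only α-hydrogen is a poorly acidic oxiranyl one.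

Step 5
Reactants: 4 1-(4-benzyloxy-3-methoxyphenyl)prop-2-en-1-one; 6 rac-2-[1-(4-benzyloxy-3-methoxyphenyl)ethenyl]oxirane
Product: 8 (4-benzyloxy-3-methoxyphenyl){(3R,4S)-4-[1-(4-benzyloxy-3-methoxyphenyl)ethenyl]oxolan-3-yl}methanone (trans), via cis-(3S,4S) epimer 7 (not isolated)
Conditions: Pd2(dba)3·CHCl3 (2.5 mol%), (R)-SEGPHOS (6 mol%), THF, rt, 4 added slowly to 6 (1.3 equiv); then DBU (0.2 equiv), rt
Reagents that add atoms: none
Why: Zerovalent palladium ionises the allylic C–O bond of 6 to a zwitterion, a 2-aryl-π-allyl complex of divalent palladium tethered to a primary alkoxide. The alkoxide adds reversibly to the unsubstituted β-carbon of 4 (O1–C5 bond), and the resulting ketone enolate, ion-paired with the allyl cation, attacks the internal allyl terminus (C3–C4 bond). The closest known reaction type is the palladium-catalysed asymmetric (3+2) annulation of vinyl epoxides and vinylethylene carbonates with Michael acceptors, enones included, and the enolate–allyl ion pair resembles that of decarboxylative allylic alkylation of ketone enolates. The tetrahydrofuran closes by 5-exo attack on the allyl unit; attack at the CH2 terminus would need a seven-membered ring, and O-allylation of the enolate is reversible under the catalyst, so the five-membered C-alkylation product is the sink. The allylic carbon (skeleton C3) is set by the ligand, because the diastereomeric π-allyl complexes from the two enantiomers of 6 interconvert by η3–η1–η3 slippage through the unsubstituted CH2 terminus faster than the ring closes. The ketone-bearing carbon (skeleton C4) is under thermodynamic control: any cis epimer 7 is equilibrated by DBU to trans 8, and β-alkoxide loss is slow because the ring C–O bond lies near the nodal plane of the exocyclic enolate. The step needs the alkoxide to be captured before the zwitterion isomerises by β-hydride loss, and ring closure to outrun addition of the enolate to a second molecule of 4; the highly electrophilic vinyl ketone serves the first need and its slow addition to an excess of 6 the second.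

Step 6
Reactants: 8 (4-benzyloxy-3-methoxyphenyl){(3R,4S)-4-[1-(4-benzyloxy-3-methoxyphenyl)ethenyl]oxolan-3-yl}methanone
Product: 9 (R)-(4-benzyloxy-3-methoxyphenyl){(3R,4S)-4-[1-(4-benzyloxy-3-methoxyphenyl)ethenyl]oxolan-3-yl}methanol
Conditions: (S)-2-methyl-CBS-oxazaborolidine (0.3 equiv), catecholborane, toluene, −78 to −40 °C; MeOH, aq. NaOH wash
Reagents that add atoms: none
Why: Corey–Bakshi–Shibata reduction: the ketone binds the catalyst boron anti to the aryl group and hydride is delivered intramolecularly to the face that gives the (R)-carbinol at Cα′. Catecholborane does not hydroborate the 1,1-disubstituted alkene at low temperature, and the base-free medium leaves C3 and C4 untouched.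

Step 7
Reactants: 9 (R)-(4-benzyloxy-3-methoxyphenyl){(3R,4S)-4-[1-(4-benzyloxy-3-methoxyphenyl)ethenyl]oxolan-3-yl}methanol
Product: 10 tert-butyl{(R)-(4-benzyloxy-3-methoxyphenyl)[(3R,4S)-4-[1-(4-benzyloxy-3-methoxyphenyl)ethenyl]oxolan-3-yl]methoxy}dimethylsilane
Conditions: TBSOTf, 2,6-lutidine, CH2Cl2, −78 to 0 °C
Reagents that add atoms: tert-butyldimethylsilyl trifluoromethanesulfonate, CC(C)(C)[Si](C)(C)OS(=O)(=O)C(F)(F)F
Why: silylation of a hindered secondary alcohol with a silyl triflate and a hindered base; the ether prevents hemiketal formation with the ketone unveiled in step 8 and keeps the hydroxyl from consuming borane in step 9.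

Step 8
Reactants: 10 tert-butyl{(R)-(4-benzyloxy-3-methoxyphenyl)[(3R,4S)-4-[1-(4-benzyloxy-3-methoxyphenyl)ethenyl]oxolan-3-yl]methoxy}dimethylsilane
Product: 12 (4-benzyloxy-3-methoxyphenyl){(3R,4R)-4-[(R)-(4-benzyloxy-3-methoxyphenyl)(tert-butyldimethylsilyloxy)methyl]oxolan-3-yl}methanone, via 1,2-diol 11 (not isolated)
Conditions: OsO4 (2 mol%), NaIO4 (4 equiv), 2,6-lutidine, 1,4-dioxane–H2O (3:1), rt
Reagents that add atoms: osmium tetroxide, O=[Os](=O)(=O)=O; sodium periodate, [Na+].[O-]I(=O)(=O)=O
Why: Lemieux–Johnson cleavage: OsO4 dihydroxylates the only alkene, and periodate cleaves diol 11 to the aryl ketone and formaldehyde and reoxidises osmium. It is preferred to ozone, which also attacks benzyl ethers and electron-rich arenes; C3 is already trans, so transient enolisation does no harm.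

Step 9
Reactants: 12 (4-benzyloxy-3-methoxyphenyl){(3R,4R)-4-[(R)-(4-benzyloxy-3-methoxyphenyl)(tert-butyldimethylsilyloxy)methyl]oxolan-3-yl}methanone
Product: 13 (S)-(4-benzyloxy-3-methoxyphenyl){(3R,4R)-4-[(R)-(4-benzyloxy-3-methoxyphenyl)(tert-butyldimethylsilyloxy)methyl]oxolan-3-yl}methanol
Conditions: (R)-2-methyl-CBS-oxazaborolidine (0.5–1.0 equiv), catecholborane, toluene, −78 to −20 °C; MeOH, aq. NaOH wash
Reagents that add atoms: none
Why: Corey–Bakshi–Shibata reduction with the antipodal catalyst sets the (S)-carbinol at Cα by the same model; the two arms now differ in oxidation level and protection, so the unlike pair of carbinols comes from the choice of catalyst antipode.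

Step 10
Reactants: 13 (S)-(4-benzyloxy-3-methoxyphenyl){(3R,4R)-4-[(R)-(4-benzyloxy-3-methoxyphenyl)(tert-butyldimethylsilyloxy)methyl]oxolan-3-yl}methanol
Product: 14 (S)-(4-benzyloxy-3-methoxyphenyl){(3R,4R)-4-[(R)-(4-benzyloxy-3-methoxyphenyl)(hydroxy)methyl]oxolan-3-yl}methanol
Conditions: TBAF, THF, 0 °C to rt
Reagents that add atoms: none
Why: fluoride cleavage of a secondary silyl ether; acid-free conditions avoid ionisation of the 4-alkoxybenzylic carbinols.

Step 11
Reactants: 14 (S)-(4-benzyloxy-3-methoxyphenyl){(3R,4R)-4-[(R)-(4-benzyloxy-3-methoxyphenyl)(hydroxy)methyl]oxolan-3-yl}methanol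
Product: 15 4-[(S)-hydroxy{(3R,4R)-4-[(R)-hydroxy(4-hydroxy-3-methoxyphenyl)methyl]oxolan-3-yl}methyl]-2-methoxyphenol
Conditions: H2 (1 atm), 10% Pd/C, EtOAc, rt; stopped when debenzylation is complete
Reagents that add atoms: none
Why: hydrogenolysis of aryl benzyl ethers over palladium on carbon; in an acid-free medium the ArO–CH2Ph bonds cleave much faster than the secondary benzylic C–OH bonds, and no stereocentre is touched.

## Compound list

1 | 4-benzyloxy-3-methoxybenzaldehyde | COc1cc(C=O)ccc1OCc1ccccc1 | starting material
2 | vinylmagnesium bromide | C=C[Mg]Br | starting material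
3 | rac-1-(4-benzyloxy-3-methoxyphenyl)prop-2-en-1-ol | C=CC(O)c1ccc(OCc2ccccc2)c(OC)c1 | intermediate
4 | 1-(4-benzyloxy-3-methoxyphenyl)prop-2-en-1-one | C=CC(=O)c1ccc(OCc2ccccc2)c(OC)c1 | intermediate
5 | rac-(4-benzyloxy-3-methoxyphenyl)(oxiran-2-yl)methanone | O=C(C1CO1)c1ccc(OCc2ccccc2)c(OC)c1 | intermediate
6 | rac-2-[1-(4-benzyloxy-3-methoxyphenyl)ethenyl]oxirane | C=C(C1CO1)c1ccc(OCc2ccccc2)c(OC)c1 | intermediate
7 | (4-benzyloxy-3-methoxyphenyl){(3S,4S)-4-[1-(4-benzyloxy-3-methoxyphenyl)ethenyl]oxolan-3-yl}methanone (cis) | COc1cc(C(=C)[C@H]2COC[C@H]2C(=O)c2ccc(OCc3ccccc3)c(OC)c2)ccc1OCc1ccccc1 | intermediate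
8 | (4-benzyloxy-3-methoxyphenyl){(3R,4S)-4-[1-(4-benzyloxy-3-methoxyphenyl)ethenyl]oxolan-3-yl}methanone (trans) | COc1cc(C(=C)[C@H]2COC[C@@H]2C(=O)c2ccc(OCc3ccccc3)c(OC)c2)ccc1OCc1ccccc1 | intermediate
9 | (R)-(4-benzyloxy-3-methoxyphenyl){(3R,4S)-4-[1-(4-benzyloxy-3-methoxyphenyl)ethenyl]oxolan-3-yl}methanol | COc1cc(C(=C)[C@H]2COC[C@@H]2[C@@H](O)c2ccc(OCc3ccccc3)c(OC)c2)ccc1OCc1ccccc1 | intermediate
10 | tert-butyl{(R)-(4-benzyloxy-3-methoxyphenyl)[(3R,4S)-4-[1-(4-benzyloxy-3-methoxyphenyl)ethenyl]oxolan-3-yl]methoxy}dimethylsilane | COc1cc(C(=C)[C@H]2COC[C@@H]2[C@@H](O[Si](C)(C)C(C)(C)C)c2ccc(OCc3ccccc3)c(OC)c2)ccc1OCc1ccccc1 | intermediate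
11 | 1-(4-benzyloxy-3-methoxyphenyl)-1-{(3R,4R)-4-[(R)-(4-benzyloxy-3-methoxyphenyl)(tert-butyldimethylsilyloxy)methyl]oxolan-3-yl}ethane-1,2-diol (both epimers at C1) | COc1cc(C(O)(CO)[C@H]2COC[C@@H]2[C@@H](O[Si](C)(C)C(C)(C)C)c2ccc(OCc3ccccc3)c(OC)c2)ccc1OCc1ccccc1 | intermediate
12 | (4-benzyloxy-3-methoxyphenyl){(3R,4R)-4-[(R)-(4-benzyloxy-3-methoxyphenyl)(tert-butyldimethylsilyloxy)methyl]oxolan-3-yl}methanone | COc1cc(C(=O)[C@H]2COC[C@@H]2[C@@H](O[Si](C)(C)C(C)(C)C)c2ccc(OCc3ccccc3)c(OC)c2)ccc1OCc1ccccc1 | intermediate
13 | (S)-(4-benzyloxy-3-methoxyphenyl){(3R,4R)-4-[(R)-(4-benzyloxy-3-methoxyphenyl)(tert-butyldimethylsilyloxy)methyl]oxolan-3-yl}methanol | COc1cc([C@@H](O)[C@H]2COC[C@@H]2[C@@H](O[Si](C)(C)C(C)(C)C)c2ccc(OCc3ccccc3)c(OC)c2)ccc1OCc1ccccc1 | intermediate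
14 | (S)-(4-benzyloxy-3-methoxyphenyl){(3R,4R)-4-[(R)-(4-benzyloxy-3-methoxyphenyl)(hydroxy)methyl]oxolan-3-yl}methanol | COc1cc([C@@H](O)[C@H]2COC[C@@H]2[C@@H](O)c2ccc(OCc3ccccc3)c(OC)c2)ccc1OCc1ccccc1 | intermediate
15 | 4-[(S)-hydroxy{(3R,4R)-4-[(R)-hydroxy(4-hydroxy-3-methoxyphenyl)methyl]oxolan-3-yl}methyl]-2-methoxyphenol | COc1cc([C@@H](O)[C@H]2COC[C@@H]2[C@@H](O)c2ccc(O)c(OC)c2)ccc1O | target

## Step count and least certain steps

Total step count: 11. Longest linear sequence: 11 steps (1 → 3 → 4 → 5 → 6 → 8 → 9 → 10 → 12 → 13 → 14 → 15). Enone 4 enters step 5 twice, once as such and once after conversion into 6.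

**Step 5 (key step).** The likeliest failures are oligomerisation of the vinyl ketone, when the enolate adds to a second enone faster than it closes onto the allyl terminus, and isomerisation of the zwitterion by β-hydride loss before the alkoxide is captured. Enantiomeric purity may also erode if ring closure competes with allyl face exchange. The fallback keeps vinyl epoxide 6 but gives the acceptor role to a doubly activated alkene, the class on which this annulation is most secure, and introduces the aryl ketone afterwards. It sets out from 6 and returns at 8.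
- Annulation of 6 with dimethyl methylidenemalonate under the same catalyst should give dimethyl (4R)-4-[1-(4-benzyloxy-3-methoxyphenyl)ethenyl]oxolane-3,3-dicarboxylate F1.
- Krapcho demethoxycarbonylation (LiCl, wet DMSO, heat) and equilibration with NaOMe should give the trans ester methyl (3R,4S)-4-[1-(4-benzyloxy-3-methoxyphenyl)ethenyl]oxolane-3-carboxylate F2.
- N,O-Dimethylhydroxylamine hydrochloride and iPrMgCl convert it into (3R,4S)-4-[1-(4-benzyloxy-3-methoxyphenyl)ethenyl]-N-methoxy-N-methyloxolane-3-carboxamide F3.
- Addition of 4-benzyloxy-3-methoxyphenylmagnesium bromide to F3 gives 8.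

**Step 9.** Poor facial selectivity is the main risk. The ketone is α-branched and flanked by the bulky silyloxy arm, and because the target needs unlike carbinols, this reduction or that of step 6 probably has to override the ring's bias; the reaction may also be slow. The fallback gives up catalyst control in favour of separation and recycling. It sets out from 12 and returns at 13. Reduction with NaBH4 in THF–MeOH at low temperature gives 13 together with its epimer (R)-(4-benzyloxy-3-methoxyphenyl){(3R,4R)-4-[(R)-(4-benzyloxy-3-methoxyphenyl)(tert-butyldimethylsilyloxy)methyl]oxolan-3-yl}methanol F8. The epimers are separated by chromatography, and F8 is returned to 12 by Dess–Martin oxidation and resubmitted.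

**Step 6.** The same facial-selectivity problem may arise with the α-branched ketone 8. The fallback uses the identical constitution of the two arms, which makes it immaterial which carbinol is formed first as long as the second is set in the opposite sense. It sets out from 8 and returns at 14.
- The epimer (S)-(4-benzyloxy-3-methoxyphenyl){(3R,4S)-4-[1-(4-benzyloxy-3-methoxyphenyl)ethenyl]oxolan-3-yl}methanol F4 is made deliberately with the matched catalyst antipode, or isolated from a NaBH4 reduction.
- Silylation gives tert-butyl{(S)-(4-benzyloxy-3-methoxyphenyl)[(3R,4S)-4-[1-(4-benzyloxy-3-methoxyphenyl)ethenyl]oxolan-3-yl]methoxy}dimethylsilane F5.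
- Cleavage with OsO4 and NaIO4 gives (4-benzyloxy-3-methoxyphenyl){(3R,4R)-4-[(S)-(4-benzyloxy-3-methoxyphenyl)(tert-butyldimethylsilyloxy)methyl]oxolan-3-yl}methanone F6.
- Reduction with the (S)-oxazaborolidine and catecholborane gives (R)-(4-benzyloxy-3-methoxyphenyl){(3R,4R)-4-[(S)-(4-benzyloxy-3-methoxyphenyl)(tert-butyldimethylsilyloxy)methyl]oxolan-3-yl}methanol F7.
- Desilylation of F7 with TBAF gives a diol identical with 14.

**Step 11.** The risk is over-reduction: hydrogenolysis of one or both benzylic C–OH bonds, which are activated by the para oxygen, alongside the benzyl ethers. The fallback shields both benzylic oxygens as bulky silyl ethers before hydrogenolysis. It sets out from 13 and returns at 15.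
- Silylation of 13 with TBSOTf and 2,6-lutidine gives (3R,4R)-3-[(S)-(4-benzyloxy-3-methoxyphenyl)(tert-butyldimethylsilyloxy)methyl]-4-[(R)-(4-benzyloxy-3-methoxyphenyl)(tert-butyldimethylsilyloxy)methyl]oxolane F9.
- Hydrogenolysis (H2, 10% Pd/C, EtOAc) gives the bis-phenol (3R,4R)-3-[(S)-(tert-butyldimethylsilyloxy)(4-hydroxy-3-methoxyphenyl)methyl]-4-[(R)-(tert-butyldimethylsilyloxy)(4-hydroxy-3-methoxyphenyl)methyl]oxolane F10.
- TBAF removes both silyl groups to give 15.

## Further compounds

F1 | step 5 | dimethyl (4R)-4-[1-(4-benzyloxy-3-methoxyphenyl)ethenyl]oxolane-3,3-dicarboxylate | COc1cc(C(=C)[C@H]2COCC2(C(=O)OC)C(=O)OC)ccc1OCc1ccccc1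
F2 | step 5 | methyl (3R,4S)-4-[1-(4-benzyloxy-3-methoxyphenyl)ethenyl]oxolane-3-carboxylate | COc1cc(C(=C)[C@H]2COC[C@@H]2C(=O)OC)ccc1OCc1ccccc1
F3 | step 5 | (3R,4S)-4-[1-(4-benzyloxy-3-methoxyphenyl)ethenyl]-N-methoxy-N-methyloxolane-3-carboxamide | COc1cc(C(=C)[C@H]2COC[C@@H]2C(=O)N(C)OC)ccc1OCc1ccccc1
F4 | step 6 | (S)-(4-benzyloxy-3-methoxyphenyl){(3R,4S)-4-[1-(4-benzyloxy-3-methoxyphenyl)ethenyl]oxolan-3-yl}methanol | COc1cc(C(=C)[C@H]2COC[C@@H]2[C@H](O)c2ccc(OCc3ccccc3)c(OC)c2)ccc1OCc1ccccc1
F5 | step 6 | tert-butyl{(S)-(4-benzyloxy-3-methoxyphenyl)[(3R,4S)-4-[1-(4-benzyloxy-3-methoxyphenyl)ethenyl]oxolan-3-yl]methoxy}dimethylsilane | COc1cc(C(=C)[C@H]2COC[C@@H]2[C@H](O[Si](C)(C)C(C)(C)C)c2ccc(OCc3ccccc3)c(OC)c2)ccc1OCc1ccccc1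
F6 | step 6 | (4-benzyloxy-3-methoxyphenyl){(3R,4R)-4-[(S)-(4-benzyloxy-3-methoxyphenyl)(tert-butyldimethylsilyloxy)methyl]oxolan-3-yl}methanone | COc1cc(C(=O)[C@H]2COC[C@@H]2[C@H](O[Si](C)(C)C(C)(C)C)c2ccc(OCc3ccccc3)c(OC)c2)ccc1OCc1ccccc1
F7 | step 6 | (R)-(4-benzyloxy-3-methoxyphenyl){(3R,4R)-4-[(S)-(4-benzyloxy-3-methoxyphenyl)(tert-butyldimethylsilyloxy)methyl]oxolan-3-yl}methanol | COc1cc([C@H](O)[C@H]2COC[C@@H]2[C@H](O[Si](C)(C)C(C)(C)C)c2ccc(OCc3ccccc3)c(OC)c2)ccc1OCc1ccccc1
F8 | step 9 | (R)-(4-benzyloxy-3-methoxyphenyl){(3R,4R)-4-[(R)-(4-benzyloxy-3-methoxyphenyl)(tert-butyldimethylsilyloxy)methyl]oxolan-3-yl}methanol | COc1cc([C@H](O)[C@H]2COC[C@@H]2[C@@H](O[Si](C)(C)C(C)(C)C)c2ccc(OCc3ccccc3)c(OC)c2)ccc1OCc1ccccc1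
F9 | step 11 | (3R,4R)-3-[(S)-(4-benzyloxy-3-methoxyphenyl)(tert-butyldimethylsilyloxy)methyl]-4-[(R)-(4-benzyloxy-3-methoxyphenyl)(tert-butyldimethylsilyloxy)methyl]oxolane | COc1cc([C@@H](O[Si](C)(C)C(C)(C)C)[C@H]2COC[C@@H]2[C@@H](O[Si](C)(C)C(C)(C)C)c2ccc(OCc3ccccc3)c(OC)c2)ccc1OCc1ccccc1
F10 | step 11 | (3R,4R)-3-[(S)-(tert-butyldimethylsilyloxy)(4-hydroxy-3-methoxyphenyl)methyl]-4-[(R)-(tert-butyldimethylsilyloxy)(4-hydroxy-3-methoxyphenyl)methyl]oxolane | COc1cc([C@@H](O[Si](C)(C)C(C)(C)C)[C@H]2COC[C@@H]2[C@@H](O[Si](C)(C)C(C)(C)C)c2ccc(O)c(OC)c2)ccc1O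
A1 | alternative 1 | (2R,3R)-2,3-bis(4-benzyloxy-3-methoxybenzyl)butanedioic acid | OC(=O)[C@H](Cc1ccc(OCc2ccccc2)c(OC)c1)[C@@H](Cc1ccc(OCc2ccccc2)c(OC)c1)C(=O)O
A2 | alternative 1 | (1S,4S,5S,8S)-4,8-bis(4-benzyloxy-3-methoxyphenyl)-3,7-dioxabicyclo[3.3.0]octane-2,6-dione (exo,exo) | COc1cc([C@H]2OC(=O)[C@H]3[C@@H]2C(=O)O[C@@H]3c2ccc(OCc3ccccc3)c(OC)c2)ccc1OCc1ccccc1
A3 | alternative 1 | (S,S)-[(3R,4R)-oxolane-3,4-diyl]bis[(4-benzyloxy-3-methoxyphenyl)methanol] (like-configured carbinols) | COc1cc([C@@H](O)[C@H]2COC[C@@H]2[C@H](O)c2ccc(OCc3ccccc3)c(OC)c2)ccc1OCc1ccccc1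
A4 | alternative 2 | 1,2-bis(4-benzyloxy-3-methoxyphenyl)ethyne | COc1cc(C#Cc2ccc(OCc3ccccc3)c(OC)c2)ccc1OCc1ccccc1
A5 | alternative 2 | 2,5-dihydrofuran | C1=CCOC1
A6 | alternative 2 | meso-(1R,5S)-6,7-bis(4-benzyloxy-3-methoxyphenyl)-3-oxabicyclo[3.2.0]hept-6-ene | COc1cc(C2=C(c3ccc(OCc4ccccc4)c(OC)c3)[C@H]3COC[C@H]32)ccc1OCc1ccccc1
A7 | alternative 2 | meso-cis-oxolane-3,4-diylbis[(4-benzyloxy-3-methoxyphenyl)methanone] | COc1cc(C(=O)[C@H]2COC[C@H]2C(=O)c2ccc(OCc3ccccc3)c(OC)c2)ccc1OCc1ccccc1
A8 | alternative 3 | bis[(E)-3-(4-benzyloxy-3-methoxyphenyl)prop-2-en-1-yl] ether | COc1cc(/C=C/COC/C=C/c2ccc(OCc3ccccc3)c(OC)c2)ccc1OCc1ccccc1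
A9 | alternative 3 | rac-1,4-bis(4-benzyloxy-3-methoxyphenyl)hexahydrofuro[3,4-d][1,2]dioxine, trans-fused, relative configuration (1S,4S,4aR,7aR) | COc1cc([C@H]2OO[C@H](c3ccc(OCc4ccccc4)c(OC)c3)[C@H]3COC[C@@H]32)ccc1OCc1ccccc1
A10 | alternative 3 | rac-[trans-oxolane-3,4-diyl]bis[(4-benzyloxy-3-methoxyphenyl)methanol] with like-configured carbinols, relative configuration shown | COc1cc([C@@H](O)[C@H]2COC[C@@H]2[C@H](O)c2ccc(OCc3ccccc3)c(OC)c2)ccc1OCc1ccccc1
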